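(The runs were computed from invented constants; scatter was added.)

in all of them: E 0.67 M

| run | D | remark | time |
|---|---|---|---|
| elm | 0.50 M | run made earlier |  |
| theta | 0.335 M |  | 30 h |
| beta | 2.68 M |  | 30 h |
| alpha | 1.01 M |  | 30 h |

- elm (time / h: X / %, Z / %): 1.50: 1, 4; 3.00: 0, 7; 5.00: 0, 10; 8.00: 0, 15; 12.0: 2, 21; 20.0: 0, 27

(scatter of a reading: 1.5 percentage points)

- which of these holds the largest part of the E at the end of theta (G / Z / X / E)
- which of these holds the largest part of the E at the end of beta (G / Z / X / E)
- which of these holds the largest part of the E at the end of alpha (G / Z / X / E)
- how much X is there at the end of alpha, in percent of the E charged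

- no earlier run changes the charge of D; that part of a forecast is a guess

Every exchange uses one D, so while the first exchange carries the traffic, what E loses D loses too. In elm, Z reads 21% at 12.0 h. Count that as E lost, take mean D as the charge less half of the loss, and you get a rate constant k of 0.0457 /M/h. This is a reading, with its scatter, and its first order in D is my assumption, since no earlier run changes D.

Now fold the givens into one number. Take 1.04 for alpha: that is N, k times mean D times time. It counts the e-foldings of E, treated as pseudo-first-order decay, so E left is e^−N. Below 0.693, E keeps more than half and must lead. Theta's 0.290 stays below, so I say E, with 74.8% left. Alpha lies above, with 35.3% left, so I say Z.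

Is one number enough? At 20.0 h elm has N = 0.345, which predicts 29.2% converted, while Z reads 27%. That gap of 2.2 percentage points sits beside a scatter of 1.5 points, so elm cannot size the later steps. Beta's 3.23 leaves 3.96% of E but says nothing of the split among Z, G and X, so I name no species for beta. For X in alpha I have only a guess, the size of elm's 2% reading.

The forecast says E for theta, G for beta, Z for alpha and 3% of X in alpha, adding for beta “though X could compete”.

    E + D → L + Z (k = 0.0500 /M/h)
    Z + D → L + G (k = 0.0110 /M/h)
    G + D → L + X (k = 0.0830 /M/h)
    L + Z → J (k = 0.0420 /M/h)

The flasks end with E largest in theta, Z in beta and Z in alpha, where X stands at 3.23%. In beta, Z holds 34.1%, X 23.3%, G 5.54% and J, made from L and Z, 32.3%. Alpha's E of 35.0% reads back as N = 1.05. In the neighbour of alpha charged with 0.61 M of D, N comes to 0.576, below 0.693, and E ends largest at 54.1%.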